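**Plan**

- Cuts (iridoid numbering: C1 acetal carbon, O2, C3=C4, C5/C9 ring fusion, C10 on C8, C11 on C4): first the C1 and C10 esters; then the pyran at O2, giving a C1/C3 dialdehyde, which is the ozonolysis product of a C1=C3 cyclopentene; then the C8–C9 bond of the cyclopentane, which in the retro direction contracts it to a cyclobutanol with C8/C10 as an acyl side chain; then C7–C8 (acyl anion + cyclobutanone), C4=C11 (Wittig) and C5–C6/C7–C9 ([2+2]).
- Forward: cyclobutane by enone–ketene acetal photocycloaddition on cyclopentenone 1; cyclopentane C5–C6–C7–C8–C9 by one-carbon ring expansion of that cyclobutane; pyran by ozonolysis of the original carbocycle and lactolisation; esters last.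
- Enabling feature: the cyclopentane carries the vicinal C7–OH/C8(OH)(CH2O–) pair, a reduced α-ketol. The ketol C7=O/C8–OH in a five-membered ring is the strain-released isomer of a 1-(oxyacetyl)cyclobutanol made of C7, C6, C5 and C9, and C9 is allylic while the C1=C3 alkene is kept.
- Stereochemistry: the one stereocenter of (S)-1 steers the [2+2] (C5, C9) and is then erased; convex-face addition fixes the cyclobutanol carbon and the ring expansion relays it to C8; the C8 hydroxyl delivers hydride to C7; C1 follows the anomeric preference of the lactol; the side-chain center comes from (S)-3-methylpentanoic acid. The target is (1R,4aR,6R,7S,7aR),(3S).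

Key step: step 10

Remark: C4 of compounds 6–16 is a temporary stereocenter, drawn as the convex-face hydroboration product (either epimer converges on 17); lactol 17 is drawn as the anomer that is acylated. "Exo" means the face of the two ring-fusion hydrogens, "endo" the face of the other ring.

**Step 1**
Reactants: 1 (S)-4-(tert-butyldimethylsilyloxy)cyclopent-2-en-1-one; 2 1,1-diethoxyethene
Product: 3 (1R,4S,5S)-4-(tert-butyldimethylsilyloxy)-6,6-diethoxybicyclo[3.2.0]heptan-2-one
Conditions: hν (350 nm, Pyrex), 2 (10 equiv), CH2Cl2, −40 °C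
Reagents that add atoms: none
Why: Enone–alkene [2+2] photocycloaddition: the triplet enone should add the ketene acetal head-to-tail (acetal carbon on the former β-carbon, C9) and anti to the silyloxy group, which sets C5 and C9 cis on the cyclobutane in one absolute sense; the minor syn adduct is removed here, before the controlling center is erased.

**Step 2**
Reactants: 3
Product: 4 (1R,5R)-6,6-diethoxybicyclo[3.2.0]hept-3-en-2-one
Conditions: DBU (1.2 equiv), CH2Cl2, 0 °C → rt
Reagents that add atoms: none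
Why: E1cB β-elimination of silanol from the β-silyloxy ketone should give the conjugated cyclopentenone, which erases the spent stereocenter and places the future C1=C3 alkene; the cis ring fusion cannot epimerise.

**Step 3**
Reactants: 4
Product: 5 (1R,5R)-6,6-diethoxy-2-methylidenebicyclo[3.2.0]hept-3-ene
Conditions: Ph3PCH3Br, KOtBu, THF, 0 °C; then 4, 0 °C → rt
Reagents that add atoms: methylenetriphenylphosphorane, C=P(c1ccccc1)(c1ccccc1)c1ccccc1, made in the flask from methyltriphenylphosphonium bromide, C[P+](c1ccccc1)(c1ccccc1)c1ccccc1.[Br-]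
Why: Wittig methylenation of the enone carbonyl (1,2-addition) installs C11 on C4 as a cross-conjugated exocyclic alkene.

**Step 4**
Reactants: 5
Product: 7 endo-2-(hydroxymethyl)-6,6-diethoxybicyclo[3.2.0]hept-3-ene, via B-alkyl-9-BBN adduct 6 (not isolated)
Conditions: 9-BBN, THF, 0 °C → rt; then NaOH, H2O2, 0 °C
Reagents that add atoms: hydrogen peroxide, OO
Why: Hydroboration–oxidation: 9-BBN should add boron to the terminal carbon of the 1,1-disubstituted exocyclic alkene from the convex face and leave the cis-disubstituted ring alkene, giving the primary C11 alcohol; the C4 center formed here is temporary.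

**Step 5**
Reactants: 7
Product: 8 TBDPS ether of 7
Conditions: TBDPSCl, imidazole, CH2Cl2, rt
Reagents that add atoms: tert-butylchlorodiphenylsilane, CC(C)(C)[Si](Cl)(c1ccccc1)c1ccccc1
Why: Standard silylation of the primary alcohol; the TBDPS ether is chosen to survive the acid of step 6.

**Step 6**
Reactants: 8
Product: 9 endo-2-[(tert-butyldiphenylsilyloxy)methyl]-cis-bicyclo[3.2.0]hept-3-en-6-one
Conditions: p-TsOH·H2O (cat.), acetone/H2O, rt
Reagents that add atoms: water, O
Why: Acid-catalysed ketal hydrolysis frees the cyclobutanone (C7), which sits on the allylic ring-fusion carbon C9; the TBDPS ether and the alkene are stable to it.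

**Step 7**
Reactants: 9
Product: 10 6-exo-(1-ethoxyvinyl)-6-endo-hydroxy carbinol derived from 9
Conditions: ethyl vinyl ether, t-BuLi, THF, −78 → 0 °C; then 9, −78 °C; NH4Cl quench at −78 °C
Reagents that add atoms: 1-ethoxyvinyllithium, [Li]C(=C)OCC, made in the flask from ethyl vinyl ether, C=COCC
Why: 1,2-Addition of an acyl anion equivalent: the lithiated enol ether should attack the cyclobutanone from the convex face, placing the future acyl group exo and the hydroxyl endo; the cold quench forestalls alkoxide-driven opening of the allylic cyclobutanol.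

**Step 8**
Reactants: 10
Product: 12 1-(6-endo-hydroxybicycloheptenyl)-2-hydroxyethanone (α,α'-dihydroxy ketone), via ethyl hemiketal 11 (not isolated)
Conditions: OsO4 (2 mol %), NMO (1.1 equiv), acetone/H2O, 0 °C
Reagents that add atoms: N-methylmorpholine N-oxide, C[N+]1([O-])CCOCC1; water, O
Why: Osmium-catalysed dihydroxylation of the electron-rich enol ether, in preference to the hindered ring alkene, and collapse of the hemiketal should give the hydroxyacetyl cyclobutanol without passing through a cation next to the strained ring.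

**Step 9**
Reactants: 12
Product: 13 triethylsilyl ether of 12 at the primary (C10) hydroxyl
Conditions: TESCl, imidazole, CH2Cl2, −20 °C
Reagents that add atoms: chlorotriethylsilane, CC[Si](Cl)(CC)CC
Why: Selective silylation of the primary hydroxyl; the tertiary cyclobutanol stays free for chelation in the next step.

**Step 10**
Reactants: 13
Product: 14 2-endo-hydroxy-2-exo-[(triethylsilyloxy)methyl]-6-endo-[(tert-butyldiphenylsilyloxy)methyl]-cis-bicyclo[3.3.0]oct-7-en-3-one
Conditions: Sc(OTf)3 (10 mol %), 4 Å MS, CH2Cl2, −20 → 0 °C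
Reagents that add atoms: none
Why: α-Ketol (acyloin) rearrangement with ring expansion, the closest known type being the Lewis-acid-catalysed conversion of 1-acylcyclobutanols into 2-hydroxy-2-alkylcyclopentanones: Sc(OTf)3 binds the tertiary hydroxyl and the ketone oxygen of 13 in a five-membered chelate, the C7–C9 ring bond shifts suprafacially to the activated carbonyl carbon C8, and the former carbinol carbon C7 becomes the ring ketone. The five-membered ring is therefore not closed by a cyclisation but by a [1,2]-carbon shift that inserts C8 between C7 and C9 of the four-membered ring; release of cyclobutane strain drives it and makes it irreversible. The new quaternary center C8 is fixed by two elements: migrating C9 keeps its configuration, and because the acyl group is exo on the carbinol carbon (step 7) and the chelate holds O7 and O8 syn-periplanar, C9 reaches C8 from the face that leaves the new hydroxyl endo (cis to C1) and the silyloxymethyl group exo (cis to H9), as in the target. The step needs C9 and not C6 to migrate, which is secured because C9 is tertiary and allylic to C1=C3 while C6 is a plain methylene. It also needs the chelated and not the open transition state, which the bidentate Lewis acid and the bulky, weakly coordinating silyl ether on O10 secure.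

**Step 11**
Reactants: 14
Product: 15 trimethylsilyl ether of 14 at the tertiary (C8) hydroxyl
Conditions: N-(trimethylsilyl)imidazole, CH2Cl2, rt
Reagents that add atoms: N-(trimethylsilyl)imidazole, C[Si](C)(C)n1ccnc1
Why: Silylation of the tertiary hydroxyl with a strong, non-basic silyl donor (no enolisation of the C7 ketone) blocks hemiacetal bridging from O8 to C3 and retro-aldol loss in the next step.

**Step 12**
Reactants: 15
Product: 17 (1S,4aR,7S,7aR)-1-hydroxy-4-(TBDPS-oxymethyl)-7-(TES-oxymethyl)-7-(TMS-oxy)-4a,5,7,7a-tetrahydro-1H-cyclopenta[c]pyran-6-one, via C1/C3 dialdehyde 16 (not isolated)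
Conditions: O3, pyridine (3 equiv), CH2Cl2, −78 °C; then PPTS (cat.), CH2Cl2, rt
Reagents that add atoms: ozone, [O-][O+]=O
Why: Ozonolysis of the cyclopentene in the presence of pyridine releases the C1/C3 dialdehyde directly; acid-catalysed lactolisation (the C3 aldehyde enolises toward C4 and adds through oxygen to the C1 aldehyde) then forms the pyran with the C3=C4 enol ether, erases C4 and leaves the C1 hydroxyl in the anomerically favoured orientation trans to the C9–C8 bond.

**Step 13**
Reactants: 17; 18 (S)-3-methylpentanoic acid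
Product: 19 (1R,4aR,7S,7aR)-1-O-[(S)-3-methylpentanoyl] ester of 17
Conditions: 18, DCC, DMAP (cat.), CH2Cl2, 0 °C
Reagents that add atoms: none
Why: Steglich esterification at the lactol oxygen should trap the predominant anomer with retention, since no bond to C1 is broken; no other free hydroxyl is present.

**Step 14**
Reactants: 19
Product: 20 C8,C10-diol (C7 ketone, C11 TBDPS ether and C1 ester kept)
Conditions: HF·pyridine, pyridine, THF, 0 °C
Reagents that add atoms: none
Why: Fluoride-mediated desilylation: buffered HF·pyridine should remove the primary triethylsilyl and the tertiary trimethylsilyl ether and leave the TBDPS ether, the acyl acetal and the enol ether.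

**Step 15**
Reactants: 21 (E)-4-hydroxycinnamic acid (p-coumaric acid)
Product: 23 (E)-3-[4-(tert-butyldimethylsilyloxy)phenyl]prop-2-enoic acid, via bis-silyl ester 22 (not isolated)
Conditions: TBSCl (2.5 equiv), imidazole, DMF, rt; then AcOH/THF/H2O, rt
Reagents that add atoms: tert-butylchlorodimethylsilane, CC(C)(C)[Si](C)(C)Cl
Why: Bis-silylation followed by selective hydrolysis of the labile silyl ester leaves the phenol protected and the acid free.

**Step 16**
Reactants: 20; 23
Product: 24 C10 (E)-4-(TBS-oxy)cinnamate of 20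
Conditions: 23, DCC, DMAP (cat.), CH2Cl2, 0 °C → rt
Reagents that add atoms: none
Why: Steglich esterification of the only reactive (primary) hydroxyl; the tertiary C8 hydroxyl does not acylate under these conditions.

**Step 17**
Reactants: 24
Product: 25 (1R,4aR,6R,7S,7aR)-6,7-diol with C11 TBDPS ether and aryl TBS ether
Conditions: Me4NBH(OAc)3, MeCN/AcOH, −30 °C
Reagents that add atoms: none
Why: Hydroxyl-directed triacetoxyborohydride reduction: exchange of acetate for the C8 hydroxyl and intramolecular hydride transfer to the concave face of the C7 ketone should give the 7,8-trans diol; esters, cinnamate and silyl ethers are inert to this reagent.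

**Step 18**
Reactants: 25
Product: 26 target, (1R,4aR,6R,7S,7aR)-6,7-dihydroxy-4-(hydroxymethyl)-7-{[(E)-3-(4-hydroxyphenyl)prop-2-enoyl]oxymethyl}-1,4a,5,6,7,7a-hexahydrocyclopenta[c]pyran-1-yl (3S)-3-methylpentanoate
Conditions: TBAF, AcOH, THF, 0 °C → rt
Reagents that add atoms: none
Why: Buffered fluoride desilylation removes the TBDPS and aryl TBS ethers without ester migration or cleavage of the acyl acetal.

**Compound list**

1 | (S)-4-(tert-butyldimethylsilyloxy)cyclopent-2-en-1-one | O=C1C=C[C@@H](O[Si](C)(C)C(C)(C)C)C1 | starting material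
2 | 1,1-diethoxyethene | C=C(OCC)OCC | starting material
3 | (1R,4S,5S)-4-(tert-butyldimethylsilyloxy)-6,6-diethoxybicyclo[3.2.0]heptan-2-one (cis-fused, silyloxy anti to the cyclobutane) | O=C1C[C@H](O[Si](C)(C)C(C)(C)C)[C@H]2C(OCC)(OCC)C[C@@H]12 | intermediate
4 | (1R,5R)-6,6-diethoxybicyclo[3.2.0]hept-3-en-2-one | O=C1C=C[C@H]2C(OCC)(OCC)C[C@@H]12 | intermediate
5 | (1R,5R)-6,6-diethoxy-2-methylidenebicyclo[3.2.0]hept-3-ene | C=C1C=C[C@H]2C(OCC)(OCC)C[C@@H]12 | intermediate
6 | 9-[(endo-6,6-diethoxybicyclo[3.2.0]hept-3-en-2-yl)methyl]-9-borabicyclo[3.3.1]nonane | C(B1C2CCCC1CCC2)[C@H]1C=C[C@H]2C(OCC)(OCC)C[C@@H]12 | intermediate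
7 | (endo-6,6-diethoxy-cis-bicyclo[3.2.0]hept-3-en-2-yl)methanol, ring fusion as in 4 | OC[C@H]1C=C[C@H]2C(OCC)(OCC)C[C@@H]12 | intermediate
8 | tert-butyldiphenylsilyl ether of 7 | CC(C)(C)[Si](c1ccccc1)(c1ccccc1)OC[C@H]1C=C[C@H]2C(OCC)(OCC)C[C@@H]12 | intermediate
9 | endo-2-[(tert-butyldiphenylsilyloxy)methyl]-cis-bicyclo[3.2.0]hept-3-en-6-one | CC(C)(C)[Si](c1ccccc1)(c1ccccc1)OC[C@H]1C=C[C@H]2C(=O)C[C@@H]12 | intermediate
10 | endo-2-[(tert-butyldiphenylsilyloxy)methyl]-6-exo-(1-ethoxyvinyl)-cis-bicyclo[3.2.0]hept-3-en-6-endo-ol | CC(C)(C)[Si](c1ccccc1)(c1ccccc1)OC[C@H]1C=C[C@H]2[C@](O)(C(=C)OCC)C[C@@H]12 | intermediate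
11 | ethyl hemiketal of 12 (both epimers at the hemiketal carbon) | CC(C)(C)[Si](c1ccccc1)(c1ccccc1)OC[C@H]1C=C[C@H]2[C@](O)(C(O)(CO)OCC)C[C@@H]12 | intermediate
12 | 1-{endo-2-[(tert-butyldiphenylsilyloxy)methyl]-6-endo-hydroxy-cis-bicyclo[3.2.0]hept-3-en-6-exo-yl}-2-hydroxyethan-1-one | CC(C)(C)[Si](c1ccccc1)(c1ccccc1)OC[C@H]1C=C[C@H]2[C@](O)(C(=O)CO)C[C@@H]12 | intermediate
13 | triethylsilyl ether of 12 at the primary hydroxyl | CC(C)(C)[Si](c1ccccc1)(c1ccccc1)OC[C@H]1C=C[C@H]2[C@](O)(C(=O)CO[Si](CC)(CC)CC)C[C@@H]12 | intermediate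
14 | 2-endo-hydroxy-2-exo-[(triethylsilyloxy)methyl]-6-endo-[(tert-butyldiphenylsilyloxy)methyl]-cis-bicyclo[3.3.0]oct-7-en-3-one (C8–OH cis to C1, C10 cis to H9) | CC(C)(C)[Si](c1ccccc1)(c1ccccc1)OC[C@H]1C=C[C@H]2[C@](O)(CO[Si](CC)(CC)CC)C(=O)C[C@@H]12 | intermediate
15 | trimethylsilyl ether of 14 at the tertiary hydroxyl | CC(C)(C)[Si](c1ccccc1)(c1ccccc1)OC[C@H]1C=C[C@H]2[C@](O[Si](C)(C)C)(CO[Si](CC)(CC)CC)C(=O)C[C@@H]12 | intermediate
16 | C1/C3 dialdehyde: cis-2-formyl-3-[1-formyl-2-(TBDPS-oxy)ethyl]cyclopentanone core with C8 OTMS and CH2OTES | O=C[C@H](CO[Si](c1ccccc1)(c1ccccc1)C(C)(C)C)[C@@H]1CC(=O)[C@@](O[Si](C)(C)C)(CO[Si](CC)(CC)CC)[C@@H]1C=O | intermediate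
17 | (1S,4aR,7S,7aR)-1-hydroxy-4-[(tert-butyldiphenylsilyloxy)methyl]-7-[(triethylsilyloxy)methyl]-7-(trimethylsilyloxy)-4a,5,7,7a-tetrahydro-1H-cyclopenta[c]pyran-6-one | O[C@H]1OC=C(CO[Si](c3ccccc3)(c3ccccc3)C(C)(C)C)[C@@H]2CC(=O)[C@@](O[Si](C)(C)C)(CO[Si](CC)(CC)CC)[C@H]12 | intermediate
18 | (S)-3-methylpentanoic acid | CC[C@H](C)CC(=O)O | starting material
19 | (1R,4aR,7S,7aR)-1-O-[(3S)-3-methylpentanoyl] ester of 17 | CC[C@H](C)CC(=O)O[C@H]1OC=C(CO[Si](c3ccccc3)(c3ccccc3)C(C)(C)C)[C@@H]2CC(=O)[C@@](O[Si](C)(C)C)(CO[Si](CC)(CC)CC)[C@H]12 | intermediate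
20 | (1R,4aR,7S,7aR)-7-hydroxy-7-(hydroxymethyl)-6-oxo-4-[(tert-butyldiphenylsilyloxy)methyl]-hexahydrocyclopenta[c]pyran-1-yl (3S)-3-methylpentanoate | CC[C@H](C)CC(=O)O[C@H]1OC=C(CO[Si](c3ccccc3)(c3ccccc3)C(C)(C)C)[C@@H]2CC(=O)[C@@](O)(CO)[C@H]12 | intermediate
21 | (E)-3-(4-hydroxyphenyl)prop-2-enoic acid (p-coumaric acid) | OC(=O)/C=C/c1ccc(O)cc1 | starting material
22 | tert-butyldimethylsilyl (E)-3-[4-(tert-butyldimethylsilyloxy)phenyl]prop-2-enoate | CC(C)(C)[Si](C)(C)OC(=O)/C=C/c1ccc(O[Si](C)(C)C(C)(C)C)cc1 | intermediate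
23 | (E)-3-[4-(tert-butyldimethylsilyloxy)phenyl]prop-2-enoic acid | OC(=O)/C=C/c1ccc(O[Si](C)(C)C(C)(C)C)cc1 | intermediate
24 | (1R,4aR,7S,7aR) C10 (E)-4-(TBS-oxy)cinnamate of 20 (C7 ketone) | CC[C@H](C)CC(=O)O[C@H]1OC=C(CO[Si](c3ccccc3)(c3ccccc3)C(C)(C)C)[C@@H]2CC(=O)[C@@](O)(COC(=O)/C=C/c3ccc(O[Si](C)(C)C(C)(C)C)cc3)[C@H]12 | intermediate
25 | (1R,4aR,6R,7S,7aR)-6,7-diol of 24 (C11 TBDPS ether, aryl TBS ether) | CC[C@H](C)CC(=O)O[C@H]1OC=C(CO[Si](c3ccccc3)(c3ccccc3)C(C)(C)C)[C@@H]2C[C@@H](O)[C@@](O)(COC(=O)/C=C/c3ccc(O[Si](C)(C)C(C)(C)C)cc3)[C@H]12 | intermediate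
26 | (1R,4aR,6R,7S,7aR)-6,7-dihydroxy-4-(hydroxymethyl)-7-{[(E)-3-(4-hydroxyphenyl)prop-2-enoyl]oxymethyl}-1,4a,5,6,7,7a-hexahydrocyclopenta[c]pyran-1-yl (3S)-3-methylpentanoate | CC[C@H](C)CC(=O)O[C@H]1OC=C(CO)[C@@H]2C[C@@H](O)[C@@](O)(COC(=O)/C=C/c3ccc(O)cc3)[C@H]12 | target

**Count and risks**

Total steps: 18. Longest linear sequence: 17 (steps 1–14 and 16–18, from 1; step 15 is the side branch).

Three steps most likely to fail:

1. Step 10. What may go wrong: loss of facial control at C8 if an open, unchelated transition state competes, or partial migration of C6 in place of C9. The fallback sets out from cyclobutanone 9 and comes back at 14; it sets C8 by hydroxyl-directed epoxidation and no longer by relay in the shift. Compound 9 is treated with ethynylmagnesium bromide (THF, −78 °C) to give the exo-ethynyl carbinol F1. Ph3PAuCl/AgSbF6 (cat., CH2Cl2) then triggers the known gold-catalysed ring expansion of 1-alkynylcyclobutanols, again through allylic C9, to the 2-methylidenecyclopentanone F2. Luche reduction (NaBH4, CeCl3, MeOH, −78 °C) from the convex face gives the endo allylic alcohol F3. VO(acac)2/t-BuOOH delivers oxygen syn to that hydroxyl, on the endo face of C8, giving the spiro-epoxy alcohol F4. Dess–Martin periodinane gives the epoxy ketone F5. Dilute HClO4 in aqueous THF opens the epoxide at the primary carbon C10 to the keto diol F6. TESCl/imidazole silylates the primary hydroxyl and gives 14.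

2. Step 8. What may go wrong: osmylation of the ring alkene competing with the enol ether, or isomerisation of the free α,α'-dihydroxy ketone during the oxidation. The fallback sets out from 10 and comes back at 12; it introduces the C10 oxygen by enol silane oxidation. Oxalic acid in wet THF hydrolyses the enol ether of 10 to the methyl ketone F7. TMSOTf/Et3N converts it into the silyl enol ether that also carries a tertiary silyl ether, F8. Rubottom oxidation (mCPBA, NaHCO3, CH2Cl2, −20 °C), which is selective for the enol silane, gives the α-silyloxy ketone F9. Citric acid in MeOH removes both trimethylsilyl groups and gives 12.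

3. Step 17. What may go wrong: slow ligand exchange at the crowded tertiary hydroxyl of the late intermediate, so that no intramolecular hydride transfer takes place, and erosion of the enol ether and acyl acetal in acetic acid. The fallback sets out from 14 and comes back at 25; it moves the reduction to a stage without acid-labile groups. Me4NBH(OAc)3 (MeCN/AcOH, −30 °C) on the bicyclic ketol 14 gives the trans-diol F10. N-(Trimethylsilyl)imidazole gives the bis(trimethylsilyl) ether F11. Ozonolysis with pyridine gives the dialdehyde F12, which PPTS closes to the lactol F13. Acylation with 18 (DCC, DMAP) gives the ester F14. HF·pyridine removes the triethylsilyl and both trimethylsilyl groups and gives the triol F15. Esterification of its primary C10 hydroxyl with 23 (DCC, DMAP, −20 °C) gives 25, and step 18 follows.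

**Further compounds**

F1 | step 10 | endo-2-[(tert-butyldiphenylsilyloxy)methyl]-6-exo-ethynyl-cis-bicyclo[3.2.0]hept-3-en-6-endo-ol | CC(C)(C)[Si](c1ccccc1)(c1ccccc1)OC[C@H]1C=C[C@H]2[C@](O)(C#C)C[C@@H]12
F2 | step 10 | 6-endo-[(tert-butyldiphenylsilyloxy)methyl]-2-methylidene-cis-bicyclo[3.3.0]oct-7-en-3-one | CC(C)(C)[Si](c1ccccc1)(c1ccccc1)OC[C@H]1C=C[C@H]2C(=C)C(=O)C[C@@H]12
F3 | step 10 | 6-endo-[(tert-butyldiphenylsilyloxy)methyl]-2-methylidene-cis-bicyclo[3.3.0]oct-7-en-3-endo-ol | CC(C)(C)[Si](c1ccccc1)(c1ccccc1)OC[C@H]1C=C[C@H]2C(=C)[C@@H](O)C[C@@H]12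
F4 | step 10 | spiro-epoxide of F3 at C8/C10 with the epoxide oxygen endo, syn to the hydroxyl | CC(C)(C)[Si](c1ccccc1)(c1ccccc1)OC[C@H]1C=C[C@H]2[C@]3(CO3)[C@@H](O)C[C@@H]12
F5 | step 10 | spiro-epoxy ketone from F4 (C7 ketone) | CC(C)(C)[Si](c1ccccc1)(c1ccccc1)OC[C@H]1C=C[C@H]2[C@]3(CO3)C(=O)C[C@@H]12
F6 | step 10 | 2-endo-hydroxy-2-exo-(hydroxymethyl)-6-endo-[(tert-butyldiphenylsilyloxy)methyl]-cis-bicyclo[3.3.0]oct-7-en-3-one | CC(C)(C)[Si](c1ccccc1)(c1ccccc1)OC[C@H]1C=C[C@H]2[C@](O)(CO)C(=O)C[C@@H]12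
F7 | step 8 | 1-{endo-2-[(tert-butyldiphenylsilyloxy)methyl]-6-endo-hydroxy-cis-bicyclo[3.2.0]hept-3-en-6-exo-yl}ethan-1-one | CC(C)(C)[Si](c1ccccc1)(c1ccccc1)OC[C@H]1C=C[C@H]2[C@](O)(C(C)=O)C[C@@H]12
F8 | step 8 | 6-endo-(trimethylsilyloxy)-6-exo-[1-(trimethylsilyloxy)vinyl] derivative of F7 | CC(C)(C)[Si](c1ccccc1)(c1ccccc1)OC[C@H]1C=C[C@H]2[C@](O[Si](C)(C)C)(C(=C)O[Si](C)(C)C)C[C@@H]12
F9 | step 8 | bis(trimethylsilyl) ether of 12 | CC(C)(C)[Si](c1ccccc1)(c1ccccc1)OC[C@H]1C=C[C@H]2[C@](O[Si](C)(C)C)(C(=O)CO[Si](C)(C)C)C[C@@H]12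
F10 | step 17 | 2-endo,3-exo-diol from 14 (7,8-trans diol, C10 triethylsilyl ether) | CC(C)(C)[Si](c1ccccc1)(c1ccccc1)OC[C@H]1C=C[C@H]2[C@](O)(CO[Si](CC)(CC)CC)[C@H](O)C[C@@H]12
F11 | step 17 | bis(trimethylsilyl) ether of F10 | CC(C)(C)[Si](c1ccccc1)(c1ccccc1)OC[C@H]1C=C[C@H]2[C@](O[Si](C)(C)C)(CO[Si](CC)(CC)CC)[C@H](O[Si](C)(C)C)C[C@@H]12
F12 | step 17 | C1/C3 dialdehyde from F11 | O=C[C@H](CO[Si](c1ccccc1)(c1ccccc1)C(C)(C)C)[C@@H]1C[C@@H](O[Si](C)(C)C)[C@@](O[Si](C)(C)C)(CO[Si](CC)(CC)CC)[C@@H]1C=O
F13 | step 17 | lactol from F12: 1-hydroxy-6,7-bis(trimethylsilyloxy)-7-(triethylsilyloxymethyl)-4-(TBDPS-oxymethyl)-hexahydrocyclopenta[c]pyran | O[C@H]1OC=C(CO[Si](c3ccccc3)(c3ccccc3)C(C)(C)C)[C@@H]2C[C@@H](O[Si](C)(C)C)[C@@](O[Si](C)(C)C)(CO[Si](CC)(CC)CC)[C@H]12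
F14 | step 17 | 1-O-[(3S)-3-methylpentanoyl] ester of F13 | CC[C@H](C)CC(=O)O[C@H]1OC=C(CO[Si](c3ccccc3)(c3ccccc3)C(C)(C)C)[C@@H]2C[C@@H](O[Si](C)(C)C)[C@@](O[Si](C)(C)C)(CO[Si](CC)(CC)CC)[C@H]12
F15 | step 17 | 6,7-dihydroxy-7-(hydroxymethyl) triol from F14 (C11 TBDPS ether, C1 ester kept) | CC[C@H](C)CC(=O)O[C@H]1OC=C(CO[Si](c3ccccc3)(c3ccccc3)C(C)(C)C)[C@@H]2C[C@@H](O)[C@@](O)(CO)[C@H]12
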